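**Plan**
1. Retrosynthetic cuts, in order: the prenyl olefin at C6 (cross-metathesis) and the C6–allyl bond (Claisen from O5); then the two bonds that tie the pyran to ring B, C3'–C4'' and C4'–O1'' (with O1''–C2''), back to a C3'–C4' aryne and 3-methylbut-2-enal; last the C3–C1' bond (Suzuki–Miyaura).
2. Enabling feature: the pyran oxygen O1'' and the styrenic carbon C4'' sit on the adjacent ring B carbons C4' and C3', and the pyran ends in a CMe2 group. Ring B plus pyran is therefore the formal adduct of an aryne and an enal: the C=O supplies O1'' and C4'', and the β-carbon closes the ring by oxa-6π electrocyclisation.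
3. Forward: acetophenone → 3-iodochromone (rings A and C); symmetric 2,6-bis(silyl)aryl triflate boronate (ring B); Suzuki union; aryne annulation builds the pyran; acid removes the helpers; Claisen and cross-metathesis place the prenyl group at C6.
4. Helpers: the second SiMe3 group (regiocontrol in the aryne step, removed in step 10), MOM on O7 (removed in step 10), allyl on O5 (carried to C6 and turned into prenyl).
5. Stereochemistry: the target has no stereocentre; the pyran olefin is cis by ring constraint and the prenyl olefin has no geometric isomers.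

Key step: step 9

Remark: isoflavone numbering is used (O1, C2–C4, C4a, C5–C8, C8a; ring B C1'–C6'), the pyran atoms fused to ring B are double-primed (O1'', C2''–C4''), and compounds 1, 6 and 14 are taken as purchased.

**Step 1**
Reactants: 1 1-(2,4,6-trihydroxyphenyl)ethan-1-one
Product: 2 1-[2,6-dihydroxy-4-(methoxymethoxy)phenyl]ethan-1-one
Conditions: MOMCl (1.05 equiv), i-Pr2NEt (1.1 equiv), CH2Cl2, 0 °C
Reagents that add atoms: chloromethyl methyl ether, COCCl
Why: Williamson-type O-alkylation; the C4 hydroxyl is the only one not hydrogen-bonded to the acetyl carbonyl and is the most acidic, so one equivalent of base and MOMCl should protect it selectively.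

**Step 2**
Reactants: 2 1-[2,6-dihydroxy-4-(methoxymethoxy)phenyl]ethan-1-one
Product: 3 1-[2-hydroxy-4-(methoxymethoxy)-6-(prop-2-en-1-yloxy)phenyl]ethan-1-one
Conditions: allyl bromide (1.1 equiv), K2CO3, acetone, reflux
Reagents that add atoms: allyl bromide, C=CCBr
Why: Williamson etherification; the two chelated hydroxyls are equivalent, and once one is allylated the other is held in a strong hydrogen bond to the ketone and should resist a second alkylation.

**Step 3**
Reactants: 3 1-[2-hydroxy-4-(methoxymethoxy)-6-(prop-2-en-1-yloxy)phenyl]ethan-1-one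
Product: 4 (E)-3-(dimethylamino)-1-[2-hydroxy-4-(methoxymethoxy)-6-(prop-2-en-1-yloxy)phenyl]prop-2-en-1-one
Conditions: N,N-dimethylformamide dimethyl acetal, toluene, 90 °C
Reagents that add atoms: N,N-dimethylformamide dimethyl acetal, COC(OC)N(C)C
Why: Condensation of the methyl ketone with the amide acetal should give the (E)-enaminone, and the chelated phenol is not methylated under these conditions.

**Step 4**
Reactants: 4 (E)-3-(dimethylamino)-1-[2-hydroxy-4-(methoxymethoxy)-6-(prop-2-en-1-yloxy)phenyl]prop-2-en-1-one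
Product: 5 3-iodo-7-(methoxymethoxy)-5-(prop-2-en-1-yloxy)-4H-chromen-4-one
Conditions: I2, pyridine, CHCl3, rt
Reagents that add atoms: iodine, [I][I]
Why: Iodine-mediated cyclisation of an o-hydroxyaryl enaminone is the standard entry to 3-iodochromones, and only the one free hydroxyl can close, which places the allyl ether at C5 and the MOM ether at C7.

**Step 5**
Reactants: 6 2,6-dibromophenol
Product: 7 (2,6-dibromophenoxy)trimethylsilane
Conditions: hexamethyldisilazane, THF, reflux; evaporation
Reagents that add atoms: hexamethyldisilazane, C[Si](C)(C)N[Si](C)(C)C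
Why: O-silylation of the phenol by the disilazane with loss of ammonia is routine and needs no work-up.

**Step 6**
Reactants: 7 (2,6-dibromophenoxy)trimethylsilane
Product: 11 2,6-bis(trimethylsilyl)phenyl trifluoromethanesulfonate, via lithium 2-bromo-6-(trimethylsilyl)phenolate 8 (not isolated), via [2-bromo-6-(trimethylsilyl)phenoxy]trimethylsilane 9 (not isolated), via lithium 2,6-bis(trimethylsilyl)phenolate 10 (not isolated)
Conditions: n-BuLi, THF, –78 °C to rt; TMSCl, –78 °C to rt; n-BuLi, –78 °C to rt; Tf2O, –78 to 0 °C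
Reagents that add atoms: chlorotrimethylsilane, C[Si](C)(C)Cl; trifluoromethanesulfonic anhydride, O=S(=O)(C(F)(F)F)OS(=O)(=O)C(F)(F)F
Why: Bromine–lithium exchange followed by 1,3 O-to-C silyl migration (retro-Brook rearrangement) is run twice and the hindered lithium phenolate is then O-triflated, the standard way to o-silylaryl triflates.

**Step 7**
Reactants: 11 2,6-bis(trimethylsilyl)phenyl trifluoromethanesulfonate
Product: 12 4-(4,4,5,5-tetramethyl-1,3,2-dioxaborolan-2-yl)-2,6-bis(trimethylsilyl)phenyl trifluoromethanesulfonate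
Conditions: [Ir(OMe)(cod)]2 (1.5 mol%), 4,4'-di-tert-butyl-2,2'-bipyridine (3 mol%), B2pin2 (1.0 equiv), cyclohexane, 80 °C
Reagents that add atoms: bis(pinacolato)diboron, CC1(C)OB(OC1(C)C)B1OC(C)(C)C(C)(C)O1
Why: Sterically controlled iridium-catalysed aromatic C–H borylation; C4 is the only ring C–H not ortho to a substituent, and o-silylaryl triflates are known to tolerate these neutral conditions.

**Step 8**
Reactants: 5 3-iodo-7-(methoxymethoxy)-5-(prop-2-en-1-yloxy)-4H-chromen-4-one; 12 4-(4,4,5,5-tetramethyl-1,3,2-dioxaborolan-2-yl)-2,6-bis(trimethylsilyl)phenyl trifluoromethanesulfonate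
Product: 13 4-[7-(methoxymethoxy)-4-oxo-5-(prop-2-en-1-yloxy)-4H-chromen-3-yl]-2,6-bis(trimethylsilyl)phenyl trifluoromethanesulfonate
Conditions: PdCl2(dppf) (5 mol%), K3PO4, 1,4-dioxane/H2O, 50 °C
Reagents that add atoms: none
Why: Suzuki–Miyaura coupling; oxidative addition into the C3–I bond of the iodochromone is much faster than into the aryl triflate, which is shielded by two flanking SiMe3 groups, and the mild fluoride-free base should leave the o-silylaryl triflate intact.

**Step 9**
Reactants: 13 4-[7-(methoxymethoxy)-4-oxo-5-(prop-2-en-1-yloxy)-4H-chromen-3-yl]-2,6-bis(trimethylsilyl)phenyl trifluoromethanesulfonate; 14 3-methylbut-2-enal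
Product: 18 3-[2,2-dimethyl-8-(trimethylsilyl)-2H-chromen-6-yl]-7-(methoxymethoxy)-5-(prop-2-en-1-yloxy)-4H-chromen-4-one, via aryne 15 (not isolated), via benzoxete 16 (not isolated), via ortho-quinone methide 17 (not isolated)
Conditions: CsF (3 equiv), 14 (5 equiv), MeCN, rt
Reagents that add atoms: none
Why: Fluoride attacks one of the two equivalent SiMe3 groups of 13 and triflate leaves, giving the C3'–C4' aryne 15 that keeps SiMe3 at C5'; the carbonyl oxygen of 14 adds to C4', the aryl anion at C3' closes on the carbonyl carbon (formal [2+2]) to benzoxete 16, 4π-electrocyclic opening gives ortho-quinone methide 17, and oxa-6π electrocyclisation of its (Z)-isomer forms the O1''–C2'' bond. The closest known reaction type is the annulation of arynes with α,β-unsaturated aldehydes to 2H-chromenes (aryne insertion into C=O, then oxa-6π), applied here to a 3-silylaryne. The four-membered ring closes by a stepwise polar [2+2] (4-exo attack of the aryl anion on the oxocarbenium carbon) and the pyran by a thermal disrotatory 6π electrocyclisation that engages the CMe2 terminus. No stereocentre results, because the benzoxete CH is lost on ring opening and C2'' carries two methyl groups. The step needs oxygen at C4' and carbon at C3': the electropositive SiMe3 at C5' distorts the aryne so that the adjacent carbon C4' is the more electrophilic one (the small carbonyl oxygen can approach next to SiMe3), the para chromonyl group pulls weakly in the same sense, and the symmetry of 13 makes it irrelevant which silyl group leaves. Excess 14 should outrun the chromone carbonyl and the allyl ether as aryne traps, the s-trans preference of 14 (its cis β-methyl clashes with the oxygen in the s-cis form) disfavours a [4+2] to a 4H-chromene, and the aryne carbons are too far from ring C for intramolecular capture.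

**Step 10**
Reactants: 18 3-[2,2-dimethyl-8-(trimethylsilyl)-2H-chromen-6-yl]-7-(methoxymethoxy)-5-(prop-2-en-1-yloxy)-4H-chromen-4-one
Product: 19 3-(2,2-dimethyl-2H-chromen-6-yl)-7-hydroxy-5-(prop-2-en-1-yloxy)-4H-chromen-4-one
Conditions: TFA/CH2Cl2 (1:5), H2O (5 equiv), 0 °C to rt, dilute; aq. NaHCO3
Reagents that add atoms: none
Why: Electrophilic ipso-protodesilylation of the aryl silane, activated by the ortho pyran oxygen, and acid hydrolysis of the MOM acetal should occur under the same conditions, while dilution and low temperature spare the chromene olefin and the allyl ether.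

**Step 11**
Reactants: 19 3-(2,2-dimethyl-2H-chromen-6-yl)-7-hydroxy-5-(prop-2-en-1-yloxy)-4H-chromen-4-one
Product: 21 3-(2,2-dimethyl-2H-chromen-6-yl)-5,7-dihydroxy-6-(prop-2-en-1-yl)-4H-chromen-4-one, via 6-allyl dienone 20 (not isolated)
Conditions: N,N-diethylaniline, 190 °C, argon, sealed tube
Reagents that add atoms: none
Why: Aromatic Claisen rearrangement ([3,3]); C6 is the only ortho carbon of the C5 ether that bears hydrogen (the other is the ring-fusion carbon C4a), so dienone 20 should tautomerise to the chelated 6-allyl-5-hydroxy compound with full regiocontrol.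

**Step 12**
Reactants: 21 3-(2,2-dimethyl-2H-chromen-6-yl)-5,7-dihydroxy-6-(prop-2-en-1-yl)-4H-chromen-4-one
Product: 22 isochandalone, 3-(2,2-dimethyl-2H-chromen-6-yl)-5,7-dihydroxy-6-(3-methylbut-2-en-1-yl)-4H-chromen-4-one
Conditions: second-generation Grubbs catalyst RuCl2(=CHPh)(PCy3)(H2IMes) (5 mol%), 2-methylbut-2-ene/CH2Cl2, 40 °C, sealed tube
Reagents that add atoms: 2-methylbut-2-ene, CC=C(C)C
Why: Olefin cross-metathesis of the terminal allyl group with excess 2-methylbut-2-ene should give the prenyl group with loss of propene; the pyran olefin, cis-disubstituted and next to the quaternary C2'', should not engage, and free phenols are tolerated.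

**Compound list**
1 | 1-(2,4,6-trihydroxyphenyl)ethan-1-one | CC(=O)c1c(O)cc(O)cc1O | starting material
2 | 1-[2,6-dihydroxy-4-(methoxymethoxy)phenyl]ethan-1-one | CC(=O)c1c(O)cc(OCOC)cc1O | intermediate
3 | 1-[2-hydroxy-4-(methoxymethoxy)-6-(prop-2-en-1-yloxy)phenyl]ethan-1-one | CC(=O)c1c(O)cc(OCOC)cc1OCC=C | intermediate
4 | (E)-3-(dimethylamino)-1-[2-hydroxy-4-(methoxymethoxy)-6-(prop-2-en-1-yloxy)phenyl]prop-2-en-1-one | CN(C)/C=C/C(=O)c1c(O)cc(OCOC)cc1OCC=C | intermediate
5 | 3-iodo-7-(methoxymethoxy)-5-(prop-2-en-1-yloxy)-4H-chromen-4-one | O=c1c(I)coc2cc(OCOC)cc(OCC=C)c12 | intermediate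
6 | 2,6-dibromophenol | Oc1c(Br)cccc1Br | starting material
7 | (2,6-dibromophenoxy)trimethylsilane | C[Si](C)(C)Oc1c(Br)cccc1Br | intermediate
8 | lithium 2-bromo-6-(trimethylsilyl)phenolate | [Li+].[O-]c1c(Br)cccc1[Si](C)(C)C | intermediate
9 | [2-bromo-6-(trimethylsilyl)phenoxy]trimethylsilane | C[Si](C)(C)Oc1c(Br)cccc1[Si](C)(C)C | intermediate
10 | lithium 2,6-bis(trimethylsilyl)phenolate | [Li+].[O-]c1c([Si](C)(C)C)cccc1[Si](C)(C)C | intermediate
11 | 2,6-bis(trimethylsilyl)phenyl trifluoromethanesulfonate | C[Si](C)(C)c1cccc([Si](C)(C)C)c1OS(=O)(=O)C(F)(F)F | intermediate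
12 | 4-(4,4,5,5-tetramethyl-1,3,2-dioxaborolan-2-yl)-2,6-bis(trimethylsilyl)phenyl trifluoromethanesulfonate | CC1(C)OB(OC1(C)C)c1cc([Si](C)(C)C)c(OS(=O)(=O)C(F)(F)F)c([Si](C)(C)C)c1 | intermediate
13 | 4-[7-(methoxymethoxy)-4-oxo-5-(prop-2-en-1-yloxy)-4H-chromen-3-yl]-2,6-bis(trimethylsilyl)phenyl trifluoromethanesulfonate | C=CCOc1cc(OCOC)cc2occ(-c3cc([Si](C)(C)C)c(OS(=O)(=O)C(F)(F)F)c([Si](C)(C)C)c3)c(=O)c12 | intermediate
14 | 3-methylbut-2-enal | CC(C)=CC=O | starting material
15 | aryne: 3-[3,4-didehydro-5-(trimethylsilyl)phenyl]-7-(methoxymethoxy)-5-(prop-2-en-1-yloxy)-4H-chromen-4-one | C=CCOc1cc(OCOC)cc2occ(C3=CC#CC([Si](C)(C)C)=C3)c(=O)c12 | intermediate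
16 | benzoxete: 3-[8-(2-methylprop-1-en-1-yl)-5-(trimethylsilyl)-7-oxabicyclo[4.2.0]octa-1,3,5-trien-3-yl]-7-(methoxymethoxy)-5-(prop-2-en-1-yloxy)-4H-chromen-4-one (racemic at the oxete CH) | C=CCOc1cc(OCOC)cc2occ(-c3cc4c(c([Si](C)(C)C)c3)OC4C=C(C)C)c(=O)c12 | intermediate
17 | ortho-quinone methide: 3-[(3Z)-3-(3-methylbut-2-en-1-ylidene)-4-oxo-5-(trimethylsilyl)cyclohexa-1,5-dien-1-yl]-7-(methoxymethoxy)-5-(prop-2-en-1-yloxy)-4H-chromen-4-one | CC(C)=C/C=C1\C(=O)C([Si](C)(C)C)=CC(c2coc3cc(OCOC)cc(OCC=C)c3c2=O)=C1 | intermediate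
18 | 3-[2,2-dimethyl-8-(trimethylsilyl)-2H-chromen-6-yl]-7-(methoxymethoxy)-5-(prop-2-en-1-yloxy)-4H-chromen-4-one | C=CCOc1cc(OCOC)cc2occ(-c3cc4c(c([Si](C)(C)C)c3)OC(C)(C)C=C4)c(=O)c12 | intermediate
19 | 3-(2,2-dimethyl-2H-chromen-6-yl)-7-hydroxy-5-(prop-2-en-1-yloxy)-4H-chromen-4-one | C=CCOc1cc(O)cc2occ(-c3ccc4c(c3)C=CC(C)(C)O4)c(=O)c12 | intermediate
20 | 6-allyl dienone: 3-(2,2-dimethyl-2H-chromen-6-yl)-7-hydroxy-6-(prop-2-en-1-yl)-4H-chromene-4,5(6H)-dione (racemic at C6) | C=CCC1C(=O)C2=C(C=C1O)OC=C(c1ccc3c(c1)C=CC(C)(C)O3)C2=O | intermediate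
21 | 3-(2,2-dimethyl-2H-chromen-6-yl)-5,7-dihydroxy-6-(prop-2-en-1-yl)-4H-chromen-4-one | C=CCc1c(O)cc2occ(-c3ccc4c(c3)C=CC(C)(C)O4)c(=O)c2c1O | intermediate
22 | isochandalone, 3-(2,2-dimethyl-2H-chromen-6-yl)-5,7-dihydroxy-6-(3-methylbut-2-en-1-yl)-4H-chromen-4-one | CC(C)=CCc1c(O)cc2occ(-c3ccc4c(c3)C=CC(C)(C)O4)c(=O)c2c1O | target

**Step count and risks**
Total steps: 12. Longest linear sequence: 9 steps (steps 1–4, then 8–12); the ring B branch (steps 5–7) joins at step 8.

Steps most likely to fail:

Step 9. The aldehyde oxygen may attack the unhindered aryne carbon C3' (steric control overriding aryne distortion), which would give the angular pyran regioisomer. The aryne may also be captured by the chromone carbonyl, or the enal may self-condense under fluoride. Fallback, setting out from 5 and coming back at 19: 5 is coupled with 4-hydroxyphenylboronic acid (PdCl2(dppf), K3PO4, dioxane/H2O, 50 °C) to 3-(4-hydroxyphenyl)-7-(methoxymethoxy)-5-(prop-2-en-1-yloxy)-4H-chromen-4-one F1. The free phenol of F1 is then condensed with 14 (PhB(OH)2, AcOH, toluene, reflux with water removal), a phenol-derived ortho-quinone methide closing by oxa-6π at either of the two equivalent ortho carbons, to give 3-(2,2-dimethyl-2H-chromen-6-yl)-7-(methoxymethoxy)-5-(prop-2-en-1-yloxy)-4H-chromen-4-one F2. The MOM ether of F2 is cleaved (HCl, MeOH/THF, 40 °C) to give 19.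

Step 8. The o-silylaryl triflate may undergo premature desilylative elimination or S–O cleavage under aqueous base, or palladium may remove the O5 allyl group. Fallback, setting out from 12 and coming back at 18: the order of union and annulation is reversed. Boronate 12 is first treated with 14 and CsF in MeCN, the same aryne annulation on the small fragment, to give 2-[2,2-dimethyl-8-(trimethylsilyl)-2H-chromen-6-yl]-4,4,5,5-tetramethyl-1,3,2-dioxaborolane F3. F3, which no longer carries a triflate, is then coupled with 5 (PdCl2(dppf), K3PO4, dioxane/H2O) to give 18.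

Step 10. Acid may oligomerise the chromene olefin, or the liberated formaldehyde equivalent may hydroxymethylate ring A, in competition with ipso-protodesilylation. Fallback, setting out from 18 and coming back at 19: the single protic-acid operation is replaced by two orthogonal, non-protic cleavages. The MOM group of 18 is transferred to a thiol (ZnBr2, n-PrSH, CH2Cl2, 0 °C) to give 3-[2,2-dimethyl-8-(trimethylsilyl)-2H-chromen-6-yl]-7-hydroxy-5-(prop-2-en-1-yloxy)-4H-chromen-4-one F4. The aryl silane of F4 is then cleaved by fluoride attack at silicon (Bu4NF, wet DMF, 70 °C) to give 19.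

**Further compounds**
F1 | step 9 | 3-(4-hydroxyphenyl)-7-(methoxymethoxy)-5-(prop-2-en-1-yloxy)-4H-chromen-4-one | C=CCOc1cc(OCOC)cc2occ(-c3ccc(O)cc3)c(=O)c12
F2 | step 9 | 3-(2,2-dimethyl-2H-chromen-6-yl)-7-(methoxymethoxy)-5-(prop-2-en-1-yloxy)-4H-chromen-4-one | C=CCOc1cc(OCOC)cc2occ(-c3ccc4c(c3)C=CC(C)(C)O4)c(=O)c12
F3 | step 8 | 2-[2,2-dimethyl-8-(trimethylsilyl)-2H-chromen-6-yl]-4,4,5,5-tetramethyl-1,3,2-dioxaborolane | CC1(C)OB(OC1(C)C)c1cc2c(c([Si](C)(C)C)c1)OC(C)(C)C=C2
F4 | step 10 | 3-[2,2-dimethyl-8-(trimethylsilyl)-2H-chromen-6-yl]-7-hydroxy-5-(prop-2-en-1-yloxy)-4H-chromen-4-one | C=CCOc1cc(O)cc2occ(-c3cc4c(c([Si](C)(C)C)c3)OC(C)(C)C=C4)c(=O)c12
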